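## Plan

- **Numbering (furanone):** O1, C2 (lactone C=O), C3 (CH3), C4 (CO2H), C5 (H and side chain C1′–C15′, ketone at C14′).
- **Cuts, in retrosynthetic order:** first C1′–C2′, which removes the chain and leaves a carboxyl on C1′. Next O1–C5 together with C1′–H, which opens the butenolide to a cis,cis-muconic half-ester. Last, the two terminal carboxyl carbons are rejoined as the C(OH)–C(OH) bond of a catechol.
- **Enabling feature:** the contiguous atoms C2–C3–C4–C5–C1′, with the C3 methyl and the C4 carboxyl, are arene carbons C3–C2–C1–C6–C5 of a 3,4-dihydroxy-2-methylbenzoate. The benzene ring fixes the tetrasubstituted C3=C4 alkene with the C2 acid cis to C5 and leaves C5=C1′ as a Z-enoate acceptor.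
- **Forward order:** catechol ester, oxidative ring opening, closure of the only ring (the five-membered butenolide), exchange of the ester carbon on C1′ (old arene C4) for the C2′–C15′ fragment with its masked ketone, then acid unmasking.
- **Stereochemistry:** the single centre C5 (R) is created in the ring closure by a chiral amine–squaramide catalyst. Every later step is neutral, radical at C1′ only, or acidic, so C5 is left alone.
- **Chain fragment:** it is made from ethyl acetoacetate and 1,11-dibromoundecane.

Key step: step 4

Assumption: the sense of induction of the squaramide catalyst on this new substrate class cannot be derived from precedent. The quinidine-derived catalyst is written, and its quinine-derived pseudo-enantiomer takes its place if a test run, read out by chiroptical comparison at the stage of the target, shows the opposite sense.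

## Route

Step 1
Reactants: 1 3,4-dimethoxy-2-methylbenzoic acid
Product: 2 3,4-dihydroxy-2-methylbenzoic acid
Conditions: BBr3 (3.5 equiv), CH2Cl2, −78 °C to rt; then ice–water
Reagents that add atoms: none
Why: Lewis-acid cleavage of aryl methyl ethers, in which boron binds each methoxy oxygen, bromide removes the methyl group by SN2 attack and aqueous work-up frees the catechol, while the carboxylic acid and the aryl methyl group are inert.

Step 2
Reactants: 2 3,4-dihydroxy-2-methylbenzoic acid
Product: 3 tert-butyl 3,4-dihydroxy-2-methylbenzoate
Conditions: Cl3CC(=NH)OtBu (2.5 equiv), THF–cyclohexane, rt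
Reagents that add atoms: tert-butyl 2,2,2-trichloroacetimidate, CC(C)(C)OC(=N)C(Cl)(Cl)Cl
Why: Alkylative esterification with a trichloroacetimidate, in which only the carboxylic acid is acidic enough to protonate the imidate, so the tert-butyl group passes to the carboxylate oxygen without attack at the ortho-hindered carbonyl and the phenols stay free in the absence of a Lewis acid.

Step 3
Reactants: 3 tert-butyl 3,4-dihydroxy-2-methylbenzoate
Product: 5 (2E,4Z)-3-(tert-butoxycarbonyl)-6-methoxy-2-methyl-6-oxohexa-2,4-dienoic acid, via o-quinone 4 (not isolated)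
Conditions: CuCl (4 equiv), pyridine–MeOH, O2 (1 atm), rt, slow addition of 3; cold dilute HCl to pH 3, extraction at 0 °C, no heating
Reagents that add atoms: dioxygen, O=O; methanol, CO
Why: Copper-mediated intradiol cleavage of a catechol (pyrocatechase-model oxygenation), in which divalent copper methoxide formed from CuCl, O2 and methanol oxidises 3 to o-quinone 4, methoxide adds to the carbonyl flanked by C–H rather than to the one shielded by the neighbouring methyl group, and scission of the dione C–C bond gives the half-ester whose free acid sits on the methyl-bearing carbon and whose 2E,4Z geometry is that of the ring.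

Step 4
Reactants: 5 (2E,4Z)-3-(tert-butoxycarbonyl)-6-methoxy-2-methyl-6-oxohexa-2,4-dienoic acid
Product: 6 tert-butyl (2R)-2-(2-methoxy-2-oxoethyl)-4-methyl-5-oxo-2,5-dihydrofuran-3-carboxylate
Conditions: squaramide from 9-amino-9-deoxy-epi-quinidine and 3,5-bis(trifluoromethyl)aniline (10 mol%), toluene–CH2Cl2, 0.05 M, −30 °C; cold silica plug
Reagents that add atoms: none
Why: Proposed new method: the quinuclidine nitrogen takes the proton of the C2 acid to form a tight ammonium carboxylate pair while the squaramide N–H bonds hold the methyl ester carbonyl, the carboxylate oxygen adds to C5 (the β-carbon of the Z-enoate) to make O1–C5, and the quinuclidinium then protonates the ester enolate at C1′ and so releases the catalyst. The closest known reaction types are amine–squaramide catalysed intramolecular oxa-Michael additions of alcohols, phenols and 2-alkenylbenzoic acids to enones and the enzymatic cycloisomerisation of 3-carboxy-cis,cis-muconate, whereas an enantioselective addition of a carboxylic acid to a muconic ester has not been described. The butenolide closes in the 5-exo-trig mode, which is easy because the 2E double bond inherited from the benzene ring holds the acid beside C5 and because the enoate is further polarised by the electron-poor C3=C4 unit attached to it. C5 is controlled by the catalyst alone: 5 is achiral but twisted about the C4–C5 single bond, its two mirror-image helical conformers present the Re or the Si face of C5 to the carboxylate, and the chiral ion pair has to bind and close the conformer that reacts on the Re face, which gives R. Site selectivity needs no help from the catalyst, since there is one free acid, the polarity of the enoate directs oxygen to C5 and not to C1′, and the tetrasubstituted C3=C4 bond cannot be reached by its own carboxyl group. Low temperature, a weakly polar solvent and moderate dilution hold back the uncatalysed, self-acid-promoted racemic closure, and taking the amine out on a cold silica plug guards 6 against retro-oxa-Michael opening or dienolate formation.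

Step 5
Reactants: 6 tert-butyl (2R)-2-(2-methoxy-2-oxoethyl)-4-methyl-5-oxo-2,5-dihydrofuran-3-carboxylate
Product: 7 2-[(2R)-3-(tert-butoxycarbonyl)-4-methyl-5-oxo-2,5-dihydrofuran-2-yl]acetic acid
Conditions: pig liver esterase, 0.2 M phosphate buffer pH 7.0, acetone (10% v/v), 25 °C; citric acid to pH 3 at 0 °C, EtOAc
Reagents that add atoms: water, O
Why: Esterase-catalysed hydrolysis at neutral pH takes only the unhindered methyl ester, since the tert-butyl ester is not accepted by the serine hydrolase and the absence of free hydroxide avoids deprotonation at C5 or C1′ and with it racemisation or retro-oxa-Michael opening.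

Step 6
Reactants: 7 2-[(2R)-3-(tert-butoxycarbonyl)-4-methyl-5-oxo-2,5-dihydrofuran-2-yl]acetic acid
Product: 8 tert-butyl (2R)-2-{2-[(1,3-dioxoisoindolin-2-yl)oxy]-2-oxoethyl}-4-methyl-5-oxo-2,5-dihydrofuran-3-carboxylate
Conditions: N-hydroxyphthalimide, N,N′-diisopropylcarbodiimide, CH2Cl2, 0 °C to rt, no amine base
Reagents that add atoms: N-hydroxyphthalimide, O=C1c2ccccc2C(=O)N1O
Why: Carbodiimide (Steglich-type) esterification converts the acid into the redox-active N-acyloxyphthalimide, and leaving out any amine base protects the β-acyloxy ester from elimination and C5 from epimerisation.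

Step 7
Reactants: 9 ethyl acetoacetate; 10 1,11-dibromoundecane
Product: 11 ethyl 2-acetyl-13-bromotridecanoate (racemic)
Conditions: NaOEt (1 equiv), EtOH, 10 (3 equiv), reflux
Reagents that add atoms: none
Why: Acetoacetic ester synthesis, in which the sodium enolate of 9 displaces one bromide of 10 by SN2 C-alkylation, the excess of dibromide suppresses reaction at both chain ends, and the new racemic centre disappears in the next step.

Step 8
Reactants: 11 ethyl 2-acetyl-13-bromotridecanoate
Product: 13 14-bromotetradecan-2-one, via 2-acetyl-13-bromotridecanoic acid 12 (not isolated)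
Conditions: 48% aq HBr, AcOH, reflux
Reagents that add atoms: water, O (its oxygen is held in 12 only and leaves again in CO2)
Why: Ketonic cleavage of the acetoacetic ester synthesis, in which acid hydrolysis gives β-keto acid 12, this loses CO2 through a six-membered transition state on heating, and the HBr medium keeps the primary bromide in place.

Step 9
Reactants: 13 14-bromotetradecan-2-one
Product: 14 2-(12-bromododecyl)-2-methyl-1,3-dioxolane
Conditions: ethylene glycol, p-TsOH·H2O (cat.), toluene, Dean–Stark, reflux
Reagents that add atoms: ethylene glycol, OCCO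
Why: Acid-catalysed ketalisation with azeotropic removal of water masks the ketone so that a Grignard reagent can be made from the bromide.

Step 10
Reactants: 8 tert-butyl (2R)-2-{2-[(1,3-dioxoisoindolin-2-yl)oxy]-2-oxoethyl}-4-methyl-5-oxo-2,5-dihydrofuran-3-carboxylate; 14 2-(12-bromododecyl)-2-methyl-1,3-dioxolane
Product: 17 tert-butyl (2R)-4-methyl-2-[13-(2-methyl-1,3-dioxolan-2-yl)tridecyl]-5-oxo-2,5-dihydrofuran-3-carboxylate, via Grignard reagent 15 (not isolated), via dialkylzinc 16 (not isolated)
Conditions: 14 (4 equiv), Mg, THF, 45 °C; ZnCl2 (2 equiv), LiCl, THF, 0 °C to rt; then 8, NiCl2(dme) (20 mol%), 4,4′-di-tert-butyl-2,2′-bipyridine (40 mol%), THF–DMF, rt; aq NH4Cl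
Reagents that add atoms: magnesium, [Mg] (held in 15 only); zinc dichloride, Cl[Zn]Cl (zinc held in 16 only)
Why: Nickel-catalysed decarboxylative Negishi-type alkyl–alkyl coupling of a redox-active ester, in which a monovalent alkylnickel species reduces the phthalimide ester by one electron, loss of CO2 gives the primary C1′ radical, capture at nickel and reductive elimination form C1′–C2′, the lactone, ketal and tert-butyl ester tolerate the weakly basic dialkylzinc, and C5, next to but not part of the radical centre, keeps its configuration.

Step 11
Reactants: 17 tert-butyl (2R)-4-methyl-2-[13-(2-methyl-1,3-dioxolan-2-yl)tridecyl]-5-oxo-2,5-dihydrofuran-3-carboxylate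
Product: 19 isomuronic acid [(2R)-4-methyl-5-oxo-2-(14-oxopentadecyl)-2,5-dihydrofuran-3-carboxylic acid], via keto tert-butyl ester 18 (not isolated)
Conditions: CF3CO2H–CH2Cl2–H2O, 0 °C to rt
Reagents that add atoms: water, O
Why: Aqueous trifluoroacetic acid first hydrolyses the dioxolane to ketone 18 and then ionises the tert-butyl ester with E1-type loss of isobutene, while the butenolide and its C5–H centre, which are labile only to base, are unaffected.

## Compound list

1 | 3,4-dimethoxy-2-methylbenzoic acid | COc1ccc(C(=O)O)c(C)c1OC | starting material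
2 | 3,4-dihydroxy-2-methylbenzoic acid | Cc1c(O)c(O)ccc1C(=O)O | intermediate
3 | tert-butyl 3,4-dihydroxy-2-methylbenzoate | Cc1c(O)c(O)ccc1C(=O)OC(C)(C)C | intermediate
4 | tert-butyl 2-methyl-3,4-dioxocyclohexa-1,5-diene-1-carboxylate (o-quinone) | CC1=C(C(=O)OC(C)(C)C)C=CC(=O)C1=O | intermediate
5 | (2E,4Z)-3-(tert-butoxycarbonyl)-6-methoxy-2-methyl-6-oxohexa-2,4-dienoic acid | CC(/C(=O)O)=C(/C=C\C(=O)OC)C(=O)OC(C)(C)C | intermediate
6 | tert-butyl (2R)-2-(2-methoxy-2-oxoethyl)-4-methyl-5-oxo-2,5-dihydrofuran-3-carboxylate | COC(=O)C[C@H]1OC(=O)C(C)=C1C(=O)OC(C)(C)C | intermediate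
7 | 2-[(2R)-3-(tert-butoxycarbonyl)-4-methyl-5-oxo-2,5-dihydrofuran-2-yl]acetic acid | OC(=O)C[C@H]1OC(=O)C(C)=C1C(=O)OC(C)(C)C | intermediate
8 | tert-butyl (2R)-2-{2-[(1,3-dioxoisoindolin-2-yl)oxy]-2-oxoethyl}-4-methyl-5-oxo-2,5-dihydrofuran-3-carboxylate | O=C(C[C@H]1OC(=O)C(C)=C1C(=O)OC(C)(C)C)ON1C(=O)c2ccccc2C1=O | intermediate
9 | ethyl acetoacetate | CCOC(=O)CC(C)=O | starting material
10 | 1,11-dibromoundecane | BrCCCCCCCCCCCBr | starting material
11 | ethyl 2-acetyl-13-bromotridecanoate (racemic) | CCOC(=O)C(CCCCCCCCCCCBr)C(C)=O | intermediate
12 | 2-acetyl-13-bromotridecanoic acid | OC(=O)C(CCCCCCCCCCCBr)C(C)=O | intermediate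
13 | 14-bromotetradecan-2-one | CC(=O)CCCCCCCCCCCCBr | intermediate
14 | 2-(12-bromododecyl)-2-methyl-1,3-dioxolane | CC1(CCCCCCCCCCCCBr)OCCO1 | intermediate
15 | [12-(2-methyl-1,3-dioxolan-2-yl)dodecyl]magnesium bromide | CC1(CCCCCCCCCCCC[Mg]Br)OCCO1 | intermediate
16 | bis[12-(2-methyl-1,3-dioxolan-2-yl)dodecyl]zinc | CC1(CCCCCCCCCCCC[Zn]CCCCCCCCCCCCC2(C)OCCO2)OCCO1 | intermediate
17 | tert-butyl (2R)-4-methyl-2-[13-(2-methyl-1,3-dioxolan-2-yl)tridecyl]-5-oxo-2,5-dihydrofuran-3-carboxylate | CC1(CCCCCCCCCCCCC[C@H]2OC(=O)C(C)=C2C(=O)OC(C)(C)C)OCCO1 | intermediate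
18 | tert-butyl (2R)-4-methyl-5-oxo-2-(14-oxopentadecyl)-2,5-dihydrofuran-3-carboxylate | CC(=O)CCCCCCCCCCCCC[C@H]1OC(=O)C(C)=C1C(=O)OC(C)(C)C | intermediate
19 | isomuronic acid, (2R)-4-methyl-5-oxo-2-(14-oxopentadecyl)-2,5-dihydrofuran-3-carboxylic acid | CC(=O)CCCCCCCCCCCCC[C@H]1OC(=O)C(C)=C1C(=O)O | target

## Step count

- **Total step count:** 11.
- **Longest linear sequence:** 8 steps (steps 1–6, 10 and 11). The chain fragment adds a three-step branch (steps 7–9).

## Steps most likely to fail

**Step 4 (new method).**
- The risk is poor facial selectivity. It could arise from uncatalysed ring closure running beside the catalysed one, from Z-to-E isomerisation of the enoate before closure, or from reversible opening of the product on the amine.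
- The fallback replaces catalysis by resolution and uses known chemistry only.
- It sets out from 5. The ring is closed without stereocontrol by gentle warming in acetic acid, the classical acid-promoted lactonisation of cis,cis-muconic acids and their half-esters. This gives racemic tert-butyl 2-(2-methoxy-2-oxoethyl)-4-methyl-5-oxo-2,5-dihydrofuran-3-carboxylate F1.
- Preparative supercritical-fluid chromatography on an amylose tris(3,5-dimethylphenylcarbamate) phase then delivers 6, where the route is rejoined.
- The unwanted tert-butyl (2S)-2-(2-methoxy-2-oxoethyl)-4-methyl-5-oxo-2,5-dihydrofuran-3-carboxylate F2 is racemised with catalytic DBU through its achiral dienolate and fed back into the separation.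

**Step 3.**
- Three processes may intervene: entry of methanol at the wrong carbonyl, conjugate addition of methanol or pyridine to the electron-poor quinone, and premature racemic lactonisation or alkene isomerisation during long contact with pyridine.
- The fallback is a stepwise, copper-free and pyridine-free cleavage, in which the step that decides the regiochemistry is separated from the oxidation.
- It sets out from 3. Ag2O in Et2O over Na2SO4 at 0 °C gives a solution of o-quinone 4.
- This solution is treated at once with mCPBA in CH2Cl2 at 0 °C. The reaction is a Baeyer–Villiger-type oxygen insertion between the two carbonyl groups, known for o-quinones. It gives the muconic anhydride tert-butyl 3-methyl-2,7-dioxo-2,7-dihydrooxepine-4-carboxylate F3.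
- Methanol at −20 °C opens the anhydride at the less hindered C7 carbonyl, and the route is rejoined at 5.

**Step 10.**
- Three processes may intervene: β-acyloxy elimination from the C1′–nickel species with opening of the lactone, 3-exo attack of the C1′ radical on the electron-poor C3=C4 bond followed by ring expansion, and slow capture of the radical.
- The fallback keeps the carboxyl carbon as C2′, which moves the reacting centre one atom further from the lactone oxygen and the alkene, and it uses a two-electron coupling.
- It sets out from 7. BH3·THF at 0 °C reduces the acid selectively to tert-butyl (2R)-2-(2-hydroxyethyl)-4-methyl-5-oxo-2,5-dihydrofuran-3-carboxylate F4.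
- An Appel reaction (I2, PPh3, imidazole) gives tert-butyl (2R)-2-(2-iodoethyl)-4-methyl-5-oxo-2,5-dihydrofuran-3-carboxylate F5.
- The chain fragment, one carbon shorter, is made from 9 and commercial 1,10-dibromodecane (BrCCCCCCCCCCBr) by the sequence of steps 7–9. The intermediates are:
  - ethyl 2-acetyl-12-bromododecanoate F6
  - transient 2-acetyl-12-bromododecanoic acid F7
  - 13-bromotridecan-2-one F8
  - 2-(11-bromoundecyl)-2-methyl-1,3-dioxolane F9
- Zinc dust with LiCl in THF converts the last of these into [11-(2-methyl-1,3-dioxolan-2-yl)undecyl]zinc bromide F10.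
- An alkyl–alkyl Negishi coupling of the iodide with this zinc reagent follows. The conditions are PdCl2(IPr)(3-chloropyridine), where IPr is 1,3-bis(2,6-diisopropylphenyl)imidazol-2-ylidene, with LiBr in THF–NMP at rt. The route is rejoined at 17.

## Further compounds

F1 | step 4 | racemic tert-butyl 2-(2-methoxy-2-oxoethyl)-4-methyl-5-oxo-2,5-dihydrofuran-3-carboxylate | COC(=O)CC1OC(=O)C(C)=C1C(=O)OC(C)(C)C
F2 | step 4 | tert-butyl (2S)-2-(2-methoxy-2-oxoethyl)-4-methyl-5-oxo-2,5-dihydrofuran-3-carboxylate | COC(=O)C[C@@H]1OC(=O)C(C)=C1C(=O)OC(C)(C)C
F3 | step 3 | tert-butyl 3-methyl-2,7-dioxo-2,7-dihydrooxepine-4-carboxylate | CC1=C(C(=O)OC(C)(C)C)C=CC(=O)OC1=O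
F4 | step 10 | tert-butyl (2R)-2-(2-hydroxyethyl)-4-methyl-5-oxo-2,5-dihydrofuran-3-carboxylate | OCC[C@H]1OC(=O)C(C)=C1C(=O)OC(C)(C)C
F5 | step 10 | tert-butyl (2R)-2-(2-iodoethyl)-4-methyl-5-oxo-2,5-dihydrofuran-3-carboxylate | ICC[C@H]1OC(=O)C(C)=C1C(=O)OC(C)(C)C
F6 | step 10 | ethyl 2-acetyl-12-bromododecanoate (racemic) | CCOC(=O)C(CCCCCCCCCCBr)C(C)=O
F7 | step 10 | 2-acetyl-12-bromododecanoic acid | OC(=O)C(CCCCCCCCCCBr)C(C)=O
F8 | step 10 | 13-bromotridecan-2-one | CC(=O)CCCCCCCCCCCBr
F9 | step 10 | 2-(11-bromoundecyl)-2-methyl-1,3-dioxolane | CC1(CCCCCCCCCCCBr)OCCO1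
F10 | step 10 | [11-(2-methyl-1,3-dioxolan-2-yl)undecyl]zinc bromide | CC1(CCCCCCCCCCC[Zn]Br)OCCO1
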